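**Strategy.** Atoms are numbered along the target SMILES, C1 (CH–OAc) to C16 (quaternary), with N12; ring A is C1–C5 plus C16, ring B C5–C8 plus C16, ring C C8–C16. Everything rests on cutting C1–C16 and C4–C5. Ring A bears oxygen at C1 and C3, 1,3-related and next to the fusion bond C16–C5: the pattern a diene oxygenated at its 1- and 3-positions imprints on a cyclopentenone C=C bond. One copper–bis(oxazoline)-catalysed Diels–Alder reaction of a 1-benzyloxy-3-silyloxybutadiene with methyl 5-oxocyclopent-1-ene-1-carboxylate closes ring A and sets C1, C5 and quaternary C16; ring C is closed later at N12–C11.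

Key step: step 5

Remarks on the chemistry (valid for all steps):
- Precursor design: the diene carries tert-butyldimethylsilyl instead of trimethylsilyl on the C3 oxygen, so that the enol ether of the cycloadduct can be isolated and protects the C3 ketone while C8 is elaborated. The dienophile is made fresh and used cold because it oligomerises.
- The ligand enantiomer in step 5 is the one that gives 9 as drawn (square-planar chelate model: ketone-endo diene on the face not covered by the tert-butyl group on the ketone side); the sense is checked by experiment.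
- The cis-diol of step 20 is drawn for osmylation anti to ring A; the other cis-diol would converge on the same enone in step 22.
- C1, C5 and C16 (step 5) and C3 (step 9) are written in every SMILES exactly as in the target.

Step 1
Reactants: 1 methyl 2-oxocyclopentane-1-carboxylate
Product: 2 methyl 2-oxo-1-(phenylselanyl)cyclopentane-1-carboxylate (racemic)
Conditions: PhSeCl, pyridine, CH2Cl2, 0 °C → rt
Reagents that add atoms: phenylselenenyl chloride, Cl[Se]c1ccccc1
Why: Electrophilic α-selenenylation of the β-keto ester enol should occur only at the doubly activated carbon between the two carbonyls, and the new stereocentre is irrelevant because step 2 destroys it.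

Step 2
Reactants: 2 methyl 2-oxo-1-(phenylselanyl)cyclopentane-1-carboxylate
Product: 4 methyl 5-oxocyclopent-1-ene-1-carboxylate, via selenoxide 3 (not isolated)
Conditions: 30% aq. H2O2, CH2Cl2, 0 °C → rt; NaHCO3 wash; solution kept cold and used at once
Reagents that add atoms: hydrogen peroxide, OO (its oxygen is found only in intermediate 3)
Why: Oxidation at selenium followed by selenoxide syn-elimination can take a hydrogen only from the ring CH2 next to the substituted carbon, so the double bond must form between the ester-bearing carbon and C5 under neutral conditions that the labile dienophile tolerates.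

Step 3
Reactants: 5 (E)-4-methoxybut-3-en-2-one; 6 benzyl alcohol
Product: 7 (E)-4-(benzyloxy)but-3-en-2-one
Conditions: PPTS (cat.), toluene, 80 °C, MeOH distilled off
Reagents that add atoms: none
Why: Acid-catalysed addition–elimination at the β-carbon (vinylogous transesterification) exchanges methoxy for benzyloxy, removal of methanol drives the equilibrium, and the conjugated E isomer is the thermodynamic product.

Step 4
Reactants: 7 (E)-4-(benzyloxy)but-3-en-2-one
Product: 8 (E)-1-(benzyloxy)-3-[(tert-butyldimethylsilyl)oxy]buta-1,3-diene
Conditions: TBSOTf, Et3N, Et2O, 0 °C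
Reagents that add atoms: tert-butyldimethylsilyl triflate, CC(C)(C)[Si](C)(C)OS(=O)(=O)C(F)(F)F
Why: Soft enolisation of the methyl ketone (silyl triflate plus amine) should give the 2-silyloxy diene without disturbing the E enol ether, and the bulky silyl group makes diene and later enol ether stable enough to isolate.

Step 5
Reactants: 4 methyl 5-oxocyclopent-1-ene-1-carboxylate; 8 (E)-1-(benzyloxy)-3-[(tert-butyldimethylsilyl)oxy]buta-1,3-diene
Product: 9 methyl (3aS,4S,7aR)-4-(benzyloxy)-6-[(tert-butyldimethylsilyl)oxy]-3-oxo-1,2,3,4,7,7a-hexahydro-3aH-indene-3a-carboxylate (cis-fused adduct: C1 benzyloxy cis to C8, C2=C3 silyl enol ether, C8 ketone, C15 ester)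
Conditions: Cu(OTf)2 (10 mol %), tBu-BOX [2,2′-(propane-2,2-diyl)bis(4-tert-butyl-4,5-dihydrooxazole)] (11 mol %, enantiomer giving the 3aS,4S,7aR adduct), 4 Å MS, CH2Cl2, −78 → −40 °C; Et3N quench
Reagents that add atoms: none
Why: Two-point binding of both carbonyl oxygens of 4 to divalent copper makes C5 strongly electrophilic, and diene 8 then cycloadds in a single concerted but asynchronous Diels–Alder event in which the C4–C5 bond, formed by the silyloxy-activated diene terminus, runs ahead of the C1–C16 bond. The closest known reaction type is the Lewis acid-catalysed [4+2] cycloaddition of 2-carboalkoxycycloalk-2-enones with 1-alkoxy-3-silyloxybutadienes, made enantioselective by Cu(OTf)2–bis(oxazoline) complexes of chelating dienophiles. Ring A (C1–C5, C16) is closed by this intermolecular [4+2] cycloaddition, which is suprafacial on the dienophile, so H5 and the C15 ester must be cis and the quaternary centre C16 is created in the same event. C5 and C16 are set together by the face of the planar chelate that the ligand leaves open (the tert-butyl group over the ketone side blocks the other face for a ketone-endo diene), and C1 is set by the endo rule, the ring ketone lying under the diene so that the E-benzyloxy group ends up cis to C8. The step needs regioselectivity, secured by the match of the nucleophilic diene carbon C4 with the doubly activated β-carbon C5, endo selectivity for ketone over ester, favoured by overlap with the ring carbonyl that is locked in plane with C5=C16, and face selectivity, secured by the rigid chelate; the silyl enol ether survives as the masked C3 ketone.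

Step 6
Reactants: 9 cis-fused adduct
Product: 10 C8 enol triflate of 9 (C7=C8, OTf on C8; ester, benzyl ether and silyl enol ether unchanged)
Conditions: KN(SiMe3)2, THF, −78 °C; PhNTf2, −78 → 0 °C
Reagents that add atoms: N-phenylbis(trifluoromethanesulfonimide), FC(F)(F)S(=O)(=O)N(c1ccccc1)S(=O)(=O)C(F)(F)F
Why: Because C16 is quaternary the C8 ketone can enolise only toward C7, so kinetic deprotonation and O-sulfonylation of the enolate should give a single enol triflate while ester, benzyl ether and silyl enol ether are inert to the hindered amide base at −78 °C.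

Step 7
Reactants: 10 C8 enol triflate; 11 allyl benzyl ether
Product: 13 cyclopentene ester bearing the 3-(benzyloxy)propyl chain C9–C11 on C8, via alkylborane 12 (not isolated)
Conditions: 11, 9-BBN, THF, rt; then 10, PdCl2(dppf) (5 mol %), AsPh3, Cs2CO3, DMF–H2O, rt
Reagents that add atoms: 9-borabicyclo[3.3.1]nonane, B1C2CCCC1CCC2 (its atoms are found only in intermediate 12)
Why: Anti-Markovnikov hydroboration of the terminal alkene and B-alkyl Suzuki–Miyaura coupling at zerovalent palladium join C9 to C8 with the double bond held at C7=C8 by the triflate, and ester, benzyl ethers and the silyl enol ether tolerate the mild carbonate base at room temperature.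

Step 8
Reactants: 13 coupling product
Product: 14 C3 ketone (enol ether of 13 hydrolysed; C1 benzyloxy retained)
Conditions: Bu4NF, AcOH, THF, 0 °C
Reagents that add atoms: none
Why: Fluoride cleaves the enol Si–O bond and acetic acid protonates the enolate at once (buffered desilylation), so the ketone is unveiled without base-induced loss of the β-benzyloxy group, whose equatorial C–O bond is in any case poorly aligned for elimination.

Step 9
Reactants: 14 C3 ketone
Product: 15 C3 methyl carbinol (3S; hydroxyl equatorial and cis to the C1 oxygen, methyl axial)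
Conditions: MeAl(OAr)2 (Ar = 2,6-di-tert-butyl-4-methylphenyl; from Me3Al + 2 ArOH), toluene, −78 °C; then MeMgBr, −78 °C
Reagents that add atoms: methylmagnesium bromide, C[Mg]Br
Why: In this amphiphilic carbonyl alkylation the very bulky aluminium phenoxide binds the C3 oxygen and blocks the equatorial approach, so the Grignard methyl enters axially on the chair that keeps C1–OBn and C5–C6 equatorial, giving the equatorial alcohol cis to the C1 oxygen while the neopentyl ester is untouched at −78 °C.

Step 10
Reactants: 15 C3 methyl carbinol
Product: 16 C15 primary alcohol (ester reduced to CH2OH)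
Conditions: LiAlH4, THF, 0 °C → rt
Reagents that add atoms: none
Why: Hydride reduction of the methyl ester gives the neopentyl alcohol, and nothing else in the molecule (isolated alkene, benzyl ethers, tertiary alkoxide) is reducible by LiAlH4.

Step 11
Reactants: 16 C15 primary alcohol
Product: 17 C15 aldehyde
Conditions: Dess–Martin periodinane, NaHCO3, CH2Cl2, rt
Reagents that add atoms: none
Why: Dess–Martin oxidation acts on the only oxidisable alcohol (the C3 hydroxyl is tertiary), and the aldehyde cannot enolise or epimerise because it sits on quaternary C16.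

Step 12
Reactants: 17 C15 aldehyde; 18 diethyl (cyanomethyl)phosphonate
Product: 20 (E)-α,β-unsaturated nitrile (C15=C14–C13≡N12), via phosphonate carbanion 19 (not isolated)
Conditions: 18, NaH, THF, 0 °C; then 17, 0 °C → rt
Reagents that add atoms: sodium hydride, [Na+].[H-] (sodium is found only in intermediate 19)
Why: Horner–Wadsworth–Emmons olefination with the small cyanomethyl carbanion adds C14, C13 and the nitrogen atom to the hindered but non-enolisable aldehyde, and the alkene geometry is immaterial because the double bond is saturated in step 13.

Step 13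
Reactants: 20 unsaturated nitrile
Product: 21 primary amine (C15H2–C14H2–C13H2–NH2), both benzyl ethers retained
Conditions: NaBH4, CoCl2·6H2O (cat.), MeOH, 0 °C → rt
Reagents that add atoms: none
Why: Co2B formed in the flask with NaBH4 reduces the nitrile to the primary amine and saturates the conjugated double bond in one operation (cobalt boride reduction of α,β-unsaturated nitriles), whereas the isolated, hindered trisubstituted C7=C8 alkene and the benzyl ethers are not attacked.

Step 14
Reactants: 21 primary amine bis(benzyl ether)
Product: 22 amino triol (free C1–OH, C3–OH and C11–OH)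
Conditions: Na, NH3(l)/THF, −78 °C; NH4Cl
Reagents that add atoms: none
Why: Dissolving-metal (Birch-type) cleavage breaks both benzylic C–O bonds by electron transfer into the arene and leaves the non-conjugated C7=C8 alkene, the amine and the alcohols alone, which catalytic hydrogenolysis could not guarantee.

Step 15
Reactants: 22 amino triol
Product: 23 N-(2-nitrophenylsulfonyl) derivative of 22 (sulfonamide N–H on C13)
Conditions: 2-NO2C6H4SO2Cl (1 equiv), Et3N, CH2Cl2, 0 °C
Reagents that add atoms: 2-nitrobenzenesulfonyl chloride, O=[N+]([O-])c1ccccc1S(=O)(=O)Cl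
Why: Sulfonylation of the primary amine is much faster than that of any hydroxyl group, so one equivalent of sulfonyl chloride should give the acidic sulfonamide required for the ring closure.

Step 16
Reactants: 23 sulfonamide triol
Product: 24 tricyclic sulfonamide (ring C closed by the N12–C11 bond; C7=C8 alkene, C1–OH and C3–OH free)
Conditions: PPh3, DEAD, toluene/THF, 0.005 M, slow addition, rt
Reagents that add atoms: none
Why: In this Fukuyama–Mitsunobu alkylation the sulfonamide N–H is the only acidic pronucleophile and only the unhindered primary C11 alcohol can be displaced (C1–OH is neopentyl secondary, C3–OH tertiary), so high dilution should close the nine-membered ring C as established for azonanes of this alkaloid class.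

Step 17
Reactants: 24 tricyclic sulfonamide
Product: 25 tricyclic secondary amine diol
Conditions: PhSH, K2CO3, DMF, rt
Reagents that add atoms: none
Why: Thiolate adds to the nitroarene (Meisenheimer complex) and releases the amine with loss of SO2, and this deprotection is placed here because a thiolate would add to the enone that is made later.

Step 18
Reactants: 25 secondary amine diol
Product: 26 N-(2,2,2-trichloroethoxycarbonyl) carbamate diol
Conditions: Cl3CCH2OCOCl, NaHCO3, CH2Cl2/H2O, 0 °C
Reagents that add atoms: 2,2,2-trichloroethyl chloroformate, ClC(=O)OCC(Cl)(Cl)Cl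
Why: Acylation of the secondary amine by the chloroformate under biphasic bicarbonate conditions is selective over the two hindered alcohols, and this carbamate has no alkene or benzylic position, so it survives osmylation, periodinane and SOCl2 and is later removed by zinc without base or strong acid.

Step 19
Reactants: 26 carbamate diol
Product: 27 carbamate 1,3-diacetate (C1–OAc and C3–OAc; C7=C8 alkene)
Conditions: Ac2O, DMAP, Et3N, CH2Cl2, rt → 40 °C
Reagents that add atoms: acetic anhydride, CC(=O)OC(C)=O
Why: Nucleophilic catalysis by 4-dimethylaminopyridine acetylates both the neopentyl secondary C1–OH and the tertiary C3–OH, which are the only free hydroxyl groups at this stage, so both acetates of the target are installed without a selectivity problem.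

Step 20
Reactants: 27 carbamate diacetate
Product: 28 C7,C8-cis-diol (hydroxyls drawn anti to ring A)
Conditions: OsO4 (cat.), N-methylmorpholine N-oxide, acetone/H2O, rt
Reagents that add atoms: N-methylmorpholine N-oxide, C[N+]1([O-])CCOCC1; water, O
Why: Catalytic osmium tetroxide dihydroxylation adds two oxygens syn to the only alkene, C7=C8, and the face of attack does not matter because C7 becomes a carbonyl in step 21 and C8 becomes trigonal in step 22.

Step 21
Reactants: 28 cis-diol
Product: 29 α-ketol (C7 ketone, tertiary C8–OH)
Conditions: Dess–Martin periodinane, NaHCO3, CH2Cl2, 0 °C → rt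
Reagents that add atoms: none
Why: Dess–Martin oxidation converts the secondary C7 alcohol into the ketone while the tertiary C8 alcohol cannot be oxidised, and buffered short exposure avoids glycol cleavage or ketol rearrangement.

Step 22
Reactants: 29 α-ketol
Product: 31 N-carbamate enone diacetate (C7 ketone with E C8=C9), via chlorosulfite 30 (not isolated)
Conditions: SOCl2, pyridine, CH2Cl2, −20 → 0 °C
Reagents that add atoms: thionyl chloride, O=S(Cl)Cl (its atoms are found only in intermediate 30)
Why: The tertiary alcohol is activated as its chlorosulfite and pyridine effects an anti E2 elimination that can use only a hydrogen on C9 (C7 is a carbonyl and C16 is quaternary), so the double bond must form at C8=C9, and the nine-membered ring favours the cis-cycloalkene, which is the E enone with C10 cis to C16.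

Step 23
Reactants: 31 N-carbamate enone diacetate
Product: 32 CNP0120442.1, the (1S,3S,5S,16S)-1,3-diacetate amino enone with E C8=C9 and free N12–H
Conditions: Zn, AcOH/THF, rt; NaHCO3 work-up
Reagents that add atoms: none
Why: Zinc reduces the trichloroethyl group (reductive β-elimination), the carbamic acid loses CO2, and the free secondary amine results under conditions too mild to touch the two acetates or the hindered enone.

Compound list
1 | methyl 2-oxocyclopentane-1-carboxylate | COC(=O)C1CCCC1=O | starting material
2 | methyl 2-oxo-1-(phenylselanyl)cyclopentane-1-carboxylate (racemic) | COC(=O)C1([Se]c2ccccc2)CCCC1=O | intermediate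
3 | methyl 2-oxo-1-(phenylseleninyl)cyclopentane-1-carboxylate (selenoxide, not isolated) | COC(=O)C1([Se](=O)c2ccccc2)CCCC1=O | intermediate
4 | methyl 5-oxocyclopent-1-ene-1-carboxylate | COC(=O)C1=CCCC1=O | intermediate
5 | (E)-4-methoxybut-3-en-2-one | CO/C=C/C(C)=O | starting material
6 | benzyl alcohol | OCc1ccccc1 | starting material
7 | (E)-4-(benzyloxy)but-3-en-2-one | CC(=O)/C=C/OCc1ccccc1 | intermediate
8 | (E)-1-(benzyloxy)-3-[(tert-butyldimethylsilyl)oxy]buta-1,3-diene | C=C(O[Si](C)(C)C(C)(C)C)/C=C/OCc1ccccc1 | intermediate
9 | methyl (3aS,4S,7aR)-4-(benzyloxy)-6-[(tert-butyldimethylsilyl)oxy]-3-oxo-1,2,3,4,7,7a-hexahydro-3aH-indene-3a-carboxylate (cis-fused Diels–Alder adduct) | c1ccccc1CO[C@H]1C=C(O[Si](C)(C)C(C)(C)C)C[C@H]2CCC(=O)[C@]21C(=O)OC | intermediate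
10 | C8 enol triflate of 9 (C7=C8–OTf) | c1ccccc1CO[C@H]1C=C(O[Si](C)(C)C(C)(C)C)C[C@H]2CC=C(OS(=O)(=O)C(F)(F)F)[C@]21C(=O)OC | intermediate
11 | allyl benzyl ether | C=CCOCc1ccccc1 | starting material
12 | B-[3-(benzyloxy)propyl]-9-borabicyclo[3.3.1]nonane (not isolated) | c1ccccc1COCCCB1C2CCCC1CCC2 | intermediate
13 | coupling product: 10 with the triflate replaced by 3-(benzyloxy)propyl (C9–C11) on C8 | c1ccccc1CO[C@H]1C=C(O[Si](C)(C)C(C)(C)C)C[C@H]2CC=C(CCCOCc3ccccc3)[C@]21C(=O)OC | intermediate
14 | C3 ketone (13 with the enol ether hydrolysed) | c1ccccc1CO[C@H]1CC(=O)C[C@H]2CC=C(CCCOCc3ccccc3)[C@]21C(=O)OC | intermediate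
15 | C3 methyl carbinol (3S, hydroxyl cis to the C1 benzyloxy group) | c1ccccc1CO[C@H]1C[C@@](C)(O)C[C@H]2CC=C(CCCOCc3ccccc3)[C@]21C(=O)OC | intermediate
16 | C15 primary alcohol | c1ccccc1CO[C@H]1C[C@@](C)(O)C[C@H]2CC=C(CCCOCc3ccccc3)[C@]21CO | intermediate
17 | C15 aldehyde | c1ccccc1CO[C@H]1C[C@@](C)(O)C[C@H]2CC=C(CCCOCc3ccccc3)[C@]21C=O | intermediate
18 | diethyl (cyanomethyl)phosphonate | N#CCP(=O)(OCC)OCC | starting material
19 | sodium cyano(diethoxyphosphoryl)methanide (not isolated) | [Na+].N#C[CH-]P(=O)(OCC)OCC | intermediate
20 | (E)-α,β-unsaturated nitrile on C16 (C15=C14–C13≡N) | c1ccccc1CO[C@H]1C[C@@](C)(O)C[C@H]2CC=C(CCCOCc3ccccc3)[C@]21/C=C/C#N | intermediate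
21 | 3-aminopropyl compound, bis(benzyl ether) | c1ccccc1CO[C@H]1C[C@@](C)(O)C[C@H]2CC=C(CCCOCc3ccccc3)[C@]21CCCN | intermediate
22 | amino triol (C1–OH, C3–OH, C11–OH, C13–NH2) | O[C@H]1C[C@@](C)(O)C[C@H]2CC=C(CCCO)[C@]21CCCN | intermediate
23 | N-(2-nitrophenylsulfonyl) amino triol | O[C@H]1C[C@@](C)(O)C[C@H]2CC=C(CCCO)[C@]21CCCNS(=O)(=O)c1ccccc1[N+](=O)[O-] | intermediate
24 | tricyclic sulfonamide, ring C closed at N12–C11 | O[C@H]1C[C@@](C)(O)C[C@H]2CC=C3CCCN(S(=O)(=O)c4ccccc4[N+](=O)[O-])CCC[C@@]321 | intermediate
25 | tricyclic secondary amine diol | O[C@H]1C[C@@](C)(O)C[C@H]2CC=C3CCCNCCC[C@@]321 | intermediate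
26 | N-(2,2,2-trichloroethoxycarbonyl) diol | O[C@H]1C[C@@](C)(O)C[C@H]2CC=C3CCCN(C(=O)OCC(Cl)(Cl)Cl)CCC[C@@]321 | intermediate
27 | N-(2,2,2-trichloroethoxycarbonyl) 1,3-diacetate with C7=C8 alkene | CC(=O)O[C@H]1C[C@@](C)(OC(C)=O)C[C@H]2CC=C3CCCN(C(=O)OCC(Cl)(Cl)Cl)CCC[C@@]321 | intermediate
28 | C7,C8-cis-diol (hydroxyls anti to ring A) | CC(=O)O[C@H]1C[C@@](C)(OC(C)=O)C[C@H]2C[C@H](O)[C@@]3(O)CCCN(C(=O)OCC(Cl)(Cl)Cl)CCC[C@@]321 | intermediate
29 | α-ketol (C7 ketone, tertiary C8–OH) | CC(=O)O[C@H]1C[C@@](C)(OC(C)=O)C[C@H]2CC(=O)[C@@]3(O)CCCN(C(=O)OCC(Cl)(Cl)Cl)CCC[C@@]321 | intermediate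
30 | chlorosulfite of 29 (not isolated) | CC(=O)O[C@H]1C[C@@](C)(OC(C)=O)C[C@H]2CC(=O)[C@@]3(OS(=O)Cl)CCCN(C(=O)OCC(Cl)(Cl)Cl)CCC[C@@]321 | intermediate
31 | N-(2,2,2-trichloroethoxycarbonyl) enone diacetate (E C8=C9) | CC(=O)O[C@H]1C[C@@](C)(OC(C)=O)C[C@H]2CC(=O)/C3=C/CCN(C(=O)OCC(Cl)(Cl)Cl)CCC[C@@]321 | intermediate
32 | CNP0120442.1, (1S,3S,5S,16S)-1,3-diacetate amino enone (E C8=C9) | CC(=O)O[C@H]1C[C@@](C)(OC(C)=O)C[C@H]2CC(=O)/C3=C/CCNCCC[C@@]321 | target

Total step count: 23 steps.
Longest linear sequence: 21 steps (1 → 2 → 4 → 9 and then steps 6–23 to 32; the diene branch 5/6 → 7 → 8 → 9 is equally long).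

Steps most likely to fail

Step 5. The cycloaddition may turn stepwise (Mukaiyama–Michael addition without ring closure), endo or facial selectivity may be eroded, or the dienophile may oligomerise before it reacts. Fallback: the cycloaddition is run without metal, thermally in toluene from 0 °C to room temperature, where it is concerted. It sets out from 4 and 8 and should give racemic material, that is 9 together with the mirror-image adduct F1. The two are separated by preparative chromatography on a chiral stationary phase, and the route is rejoined at 9.

Step 16. Intermolecular N-alkylation (oligomerisation) may outrun the slow nine-membered ring closure. Fallback: ring C is closed by sulfonamide alkylation of a preformed halide instead of redox condensation. Setting out from 23, the primary C11 alcohol alone is converted into the primary iodide F2 (PPh3, I2, imidazole, CH2Cl2, 0 °C). Slow addition of this iodide to Cs2CO3 and Bu4NI in MeCN at 60 °C under high dilution should then give 24, where the route is rejoined.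

Step 22. The activated tertiary alcohol may be substituted by chloride, or elimination may run through the ring conformer that leads to the strained ring-trans alkene. Fallback: setting out from 29, the Burgess reagent (toluene, 50 °C) dehydrates by a chloride-free syn-elimination. Any ring-trans enone F3 that forms is then equilibrated with catalytic iodine in CH2Cl2 under visible light; the less strained ring-cis isomer 31 is the expected thermodynamic product, and the route is rejoined there.

Further compounds
F1 | step 5 | methyl (3aR,4R,7aS)-4-(benzyloxy)-6-[(tert-butyldimethylsilyl)oxy]-3-oxo-1,2,3,4,7,7a-hexahydro-3aH-indene-3a-carboxylate (enantiomer of 9) | c1ccccc1CO[C@@H]1C=C(O[Si](C)(C)C(C)(C)C)C[C@@H]2CCC(=O)[C@@]21C(=O)OC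
F2 | step 16 | primary C11 iodide of sulfonamide 23 | O[C@H]1C[C@@](C)(O)C[C@H]2CC=C(CCCI)[C@]21CCCNS(=O)(=O)c1ccccc1[N+](=O)[O-]
F3 | step 22 | ring-trans (Z C8=C9) isomer of enone 31 | CC(=O)O[C@H]1C[C@@](C)(OC(C)=O)C[C@H]2CC(=O)/C3=C\CCN(C(=O)OCC(Cl)(Cl)Cl)CCC[C@@]321
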